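(The data are calculated for substances that don't exist; scatter was added.)

At early times the cedar run at 4.00 min already held 40% monomer in chains against 5% over-reaction product, so what I wanted to watch was how fast the first turns into the second.

all flasks: free monomer 0.020 M

| run | initiator | remark | time |
|---|---|---|---|
| cedar | 0.28 mM | run made earlier |  |
| birch | 0.44 mM | run made earlier |  |
| midnight | 0.20 mM |  | 25 min |
| spring | 0.20 mM |  | 30 min |

| run | time / min | monomer in chains / % | over-reaction product / % | free monomer / % |
|---|---|---|---|---|
| cedar | 4.00 | 40 | 5 | 50 |
| cedar | 8.00 | 56 | 9 | 30 |
| cedar | 12.0 | 63 | 19 | 18 |
| cedar | 15.0 | 61 | 23 | 14 |
| birch | 2.00 | 28 | 2 | 64 |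
| birch | 5.00 | 56 | 5 | 39 |
| birch | 10.0 | 64 | 21 | 16 |
| birch | 15.0 | 64 | 28 | 7 |

(standard deviation of a reading: 1.5 percentage points)
- percent here means free monomer units held: one homo dimer or idle adduct counts as two
- what is said of monomer in chains includes idle adduct
- steps under discussion: initiator -> 2 initiating radical; free monomer + initiating radical -> growing radical + monomer in chains; free monomer + growing radical -> monomer in chains + growing radical; 2 growing radical -> dead chain; 2 free monomer -> homo dimer; free monomer + monomer in chains <-> idle adduct; monomer in chains -> over-reaction product
- in an amount of monomer in chains, one idle adduct counts as one monomer in chains
* which of these there is most of at the end, counted by the free monomer in it, midnight (free monomer / monomer in chains / over-reaction product)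
* which of these there is most of at the end, counted by the free monomer in it, spring (free monomer / monomer in chains / over-reaction product)
* the largest of these amounts at the end, in percent of the free monomer charged, midnight
* the largest of these amounts at the end, in percent of the free monomer charged, spring

I took the over-reaction as first order, with rate k·c(monomer in chains), and read k in two ways. The first way divided the last product reading by the time integral of c(monomer in chains) up to then. This gave 0.0330 /min in cedar and 0.0362 /min in birch.

The second way ignored the product readings. It took what free monomer and chains together lost over the last interval, per unit of chains. Cedar gave 0.0323 /min, which agreed with the first way, but birch gave 0.0281 /min, which parted from it. The second way was the one that cheated: its birch figure is a difference of 9 percentage points built from four readings, each good to 1.5 points, while the first way leans on one reading of 28%.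

So I kept the first way's mean, 0.0346 /min, which makes 20.0 min the half-life of monomer in chains against over-reaction.

Cedar's two last readings of free monomer showed it falling at 0.0838 /min, faster than k by a factor of 2.42, so I let it keep feeding the chains at that rate while the chains went on with that half-life. I started from cedar's readings at 15.0 min, although midnight and spring carry 0.20 mM of initiator against cedar's 0.28 mM. After 0.499 half-lives, for midnight, this gave 49.7% monomer in chains and 6.06% free monomer; counting the rest of the charge as product, that left 44.2% product, so chains led. After 0.749, for spring, it gave 43.7% monomer in chains and 52.3% product, so product led.

The forecast, which held the step “first order in chains”, said monomer in chains at 51% for midnight, above my figure, and over-reaction product at 51% for spring, below mine.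

Midnight held 50.4% monomer in chains and spring 51.6% over-reaction product. Midnight still had 5.97% free monomer at 25.0 min. Letting midnight's 50.4% chains decay over 0.250 half-lives and adding the 2.3 points of free monomer spent meanwhile gave 44.7% for spring, where the flask stood at 44.3%.

    initiator → 2 initiating radical (k = 2.50 × 10⁻⁴ /s)
    free monomer + initiating radical → growing radical + monomer in chains (k = 89000 /M/s)
    free monomer + growing radical → monomer in chains + growing radical, rate k3*[growing radical]*[free monomer] (k = 9700 /M/s)
    2 growing radical → dead chain (k = 1.00 × 10⁶ /M/s)
    2 free monomer → homo dimer (k = 3.80 × 10⁻⁵ /M/s)
    free monomer + monomer in chains ⇌ idle adduct, settled at all times (K = 12.0 /M)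
    monomer in chains → over-reaction product (k = 6.20 × 10⁻⁴ /s)

Spring left until 80 min runs 2.50 of my half-lives further, so its 48.0% of chains and free monomer, all counted as chains, should shrink to 8.50%. That neighbour held 7.88% monomer in chains and 0% free monomer.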